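## Structural features

The target is a hexacyclic coumaronochromone: benzene ring A, pyranone ring C, a furan and benzene ring B are fused in a row, the furan being closed by the C3–C1' bond and by an oxygen that links C2 to C2'. Ring A carries the chelated 5-OH, a methyl group on C6 and the 2,2-dimethyl-2H-chromene ring F, fused at C7 (oxygen) and C8 (carbon). Ring B carries a free OH on C5', hydrogen on C6' and the 2,2-dimethyl-dihydropyran ring E, fused at C4' (oxygen) and C3' (carbon). The only stereocentres are the neighbouring carbinol carbons C3 and C4 of ring E, (3R,4S), a trans-diol set between the gem-dimethyl carbon and ring B. Fragile sites are the benzylic C4–OH (ortho and para to ring B oxygens, so it ionises and epimerises in acid), the chromene alkene (acid, electrophiles, hydrogenation), the hydroquinone-type ring B (oxidants) and the acetal-like C2 (hard nucleophiles). The real difficulty is the fully substituted, tri-oxygenated ring B, which must be bonded to C3 of the chromone and to the stereodefined diol ring; a second, quieter problem is telling apart the three oxygens of ring A (O1, 5-O, 7-O). Ring B has para oxygens on C2' and C5', an O–C4'=C3'–C unit that looks like a cyclic enol ether, and hydrogen on C6'. That is the pattern of a Dötz phenol: C5' is the carbene carbon, C2' an inserted CO, C6' and C1' a terminal alkyne, and C4' and C3' the double bond of a 6-metalated dihydropyran, so ring E with both stereocentres can be carried in unchanged from the chiral pool.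

## Logic of the disconnections

31 to 30. Only two O–Si bonds and one O–alkyl bond are cut. All hydroxyls of rings B and E are masked by fluoride-labile groups, so one reagent finishes the synthesis and no acid reaches the benzylic carbinol. The demand is that the aryl 2-(trimethylsilyl)ethyl ether fragments under fluoride.

30 to 29. The furan C2–O bond is cut, leaving a free C2' phenol beside a methylsulfanyl leaving group on C2. This turns the pentacyclic core into a 3-arylchromone whose central C3–C1' bond can come from an alkyne. The forward step must be an intramolecular addition–elimination at C2.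

29 to 13 and 27. Ring B is taken apart completely: C5'–C6', C1'–C2' and C2'–C3' are cut and C2' goes back to a carbonyl ligand. This is the cut that removes the pentasubstituted arene, leaving a terminal alkyne on the chromone and a carbene on the enol ether carbon of ring E. The forward step needs regioselective alkyne insertion and must tolerate the thioether, the chelated phenol and the chromene.

13 to 11 to 8. The bond between the carbene carbon and C6 of the dihydropyran is cut back to a vinyl anion and a chromium carbonyl. The oxygen substituent of the carbene is introduced from the acylchromate 11 by acylation and exchange with an alcohol, because acylmetalates are not cleanly alkylated by 2-(trimethylsilyl)ethyl electrophiles. That ether is chosen because it is the only carbene alkoxy group here that can later be removed without acid, hydrogen or an oxidant.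

8 to 7. The O1–C6 bond of the enol ether is cut to give an alkynol. This replaces an acid-sensitive heterocycle by an open chain whose two stereocentres come straight from the chiral pool. The forward step must cyclise in the endo sense with a tertiary hydroxyl, and the diol must carry acyclic silyl ethers, since a trans-fused acetonide would strain the ring being formed.

7 to 6 to 5. The terminal alkyne carbon is removed, which leads back to a lactol and then a γ-lactone. The lactone hides the tertiary alcohol and activates the other chain end for a one-carbon homologation.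

5 to 3 to 2 to 1. Two C–CH3 bonds are cut and the C2-symmetric diester is desymmetrised through its half-ester. A carboxylate does not react with a methyl Grignard reagent, so the choice of which end becomes the gem-dimethyl carbinol is made chemoselectively and not statistically. The (2R,3R) centres of 1 become (3R,4S) in 8 with no change in space: the second descriptor changes only because the former carboxyl carbon drops in priority.

27 to 26 to 24 and 25. The C3–C(sp) bond is cut to a vinyl iodide and a silyl-protected ethyne. The forward coupling needs a base that does not open the chromone.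

24 to 22 and 23. Ring F is cut at C8–C and O7–C. Because C6 carries the methyl group and the 5-OH is chelated, only one chromene can form from 22.

22 to 21 to 20. The two O–CH3 bonds and the C3–I bond are cut. Iodine is introduced before ring F exists, so that no styrene-type alkene competes for the electrophile; the ethers are cleaved before any acid-sensitive group is present.

20 to 18. Ring C is cut at O1–C2 and C3–C2, with C2 coming from a one-carbon thiocarbonyl reagent. In 18 only one oxygen is free, so ring C can close in one direction only.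

18 to 16 to 14. The aryl–acyl bond and then the phenol C–O bond are cut. Starting from the corresponding free triol would give a ketone with two different ortho hydroxyls, and ring C could then close to a 6-methyl or an 8-methyl chromone. In 16 the future O1 is the only free oxygen; it is introduced at the one unhindered C–H of 14.

## Other disconnections considered

Alternative 1: The cut goes through the furan: C2–C3 and C2–O(furan) are removed and C2 becomes the carbon of tert-butyl isocyanide A3. In the forward sense the alpha-hydroxy ketone A1 is dehydrated to the aroyl ortho-quinone methide A2. A3 then adds to the methide carbon and is captured by the phenoxide oxygen, a formal [4+1] annulation that should give the 2-(tert-butylamino)-3-aroylbenzofuran A4. Ring C would follow by unmasking the MOM-protected phenol and displacing the amine at C2; ring F would follow by de-allylation and chromenylation.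
- In its favour: two bonds from a cheap one-carbon reagent under metal-free polar conditions, C2 at the right oxidation level, and ring A oxygens already distinguished by their protecting groups.
- Against it here: ring B must exist before the key step as a pentasubstituted arene carrying ring E, so the hardest part of the molecule is only moved into the synthesis of A1. The C2' phenol is ortho to two benzylic leaving groups, the carbinol and the C4 acetate of ring E, so a quinone methide can also form at C4 and erase that stereocentre. Closing ring C means expelling a hindered amine from an electron-rich 2-aminofuran, and three or four more steps are needed for ring F and deprotection.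
- Comparison: on structure the chosen plan is stronger, because step 17 creates ring B from 13 and 27 instead of presupposing it. On mechanism Alternative 1 is the equal or the better: no stoichiometric chromium, no air-sensitive carbene complex, simple ionic steps. On step economy the two are about equal up to the key step, but Alternative 1 needs more steps after it, and its stereocentres face the acid of its own key step, whereas those of 13 pass through step 17 under neutral conditions.

Alternative 2: Both pyran rings are cut at once: C8–C and O7–C of ring F, C3'–C and O4'–C of ring E. This leads back to the bis(1,1-dimethylprop-2-ynyl) ether A5 of a flat tetracyclic coumaronochromone. On heating, each aryl propargyl ether should undergo Claisen rearrangement to an ortho-allenyl dienone, a 1,5-hydrogen shift to a quinone methide-type dienone and an oxa-6π electrocyclisation, giving the hexacyclic bis-chromene A6. Ring E would then need an enantioselective epoxidation and a trans-selective hydrolytic opening.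
- In its favour: four bonds and two rings in one reagent-free step, regiochemistry fixed by blocked ortho positions (C6 methyl, C5' acetoxy), an achiral precursor with few protecting groups, and no metal. In ring-forming economy it is the better of the two plans.
- Against it here: A6 has no stereocentre and two almost identical 2,2-dimethylchromene double bonds. The oxidation must pick the ring E alkene (favoured only moderately by the more electron-rich ring B), set absolute configuration by catalyst control, and then open a benzylic epoxide with clean inversion. Such electron-rich benzylic positions tend to open through cations, which mixes cis- and trans-diols.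
- Comparison: structurally the alternative postpones the only stereochemical problem to the end, on the most valuable intermediate, while the chosen plan fixes both centres in 1 and never has to distinguish ring E from ring F. Mechanistically both key steps are pericyclic cascades of known type and are equals in precedent. In step count Alternative 2 would be shorter if the diol end-game worked in two or three steps, but that end-game is its least secure part.

Alternative 3: Ring C is cut at C3–C4 and O1–C2. The ring A benzodioxinone A7, irradiated near 300 nm, would lose its acetonide carbonyl unit and give the quinoketene A8. This oxa-diene should add across the C2=C3 bond of the ring B/E 2-silyloxybenzofuran A9, C3 bonding to the ketene carbon and the dienone oxygen to C2. Loss of the silyloxy group then aromatises ring C to the pentacyclic coumaronochromone A10, still without ring F.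
- In its favour: a convergent union that forms ring C at the right oxidation level, O1 defined by the dioxinone, ring E stereocentres brought in ready-made, no metal.
- Against it here: A9 again contains the whole of ring B, so that arene and its lactone precursor must be made separately. A9 is a hydrolytically labile ketene acetal of an electron-rich hydroquinone, and the product chromone absorbs at the irradiation wavelength. Ring F is still missing, which means acidic MOM cleavage next to a benzylic acetate on ring E, chromenylation and de-acetylation: three or more steps after the key step.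
- Comparison: in ring A regiocontrol the alternative is the equal of the chosen plan (A7 fixes O1 just as 16 does), and in convergence it is also equal; it is better in avoiding chromium. It is weaker because it does not simplify ring B, depends on a photochemical step with strongly absorbing partners, and leaves a longer and more acid-exposed end-game than steps 18 and 19.

Key step: step 17

Assumption: in the SMILES the chromium–carbon bonds of carbene and carbonyl ligands are written as double bonds and the arene complex 28 as the arene plus a Cr(CO)3 fragment joined by a dot; 1, 14, 23 and 25 are bought.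

## Route

Step 1
Reactants: 1 diethyl L-tartrate (diethyl (2R,3R)-2,3-dihydroxybutanedioate)
Product: 2 diethyl (2R,3R)-2,3-bis(tert-butyldimethylsilyloxy)butanedioate
Conditions: TBSOTf (2.3 equiv), 2,6-lutidine, CH2Cl2, 0 to 23 °C
Reagents that add atoms: tert-butyldimethylsilyl trifluoromethanesulfonate, CC(C)(C)[Si](C)(C)OS(=O)(=O)C(F)(F)F
Why: Silylation of both secondary alcohols with a silyl triflate and a hindered base; the stereocentres are not touched, and acyclic silyl ethers are chosen because they survive every step up to the final fluoride treatment.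

Step 2
Reactants: 2 diethyl (2R,3R)-2,3-bis(tert-butyldimethylsilyloxy)butanedioate
Product: 3 (2R,3R)-2,3-bis(tert-butyldimethylsilyloxy)-4-ethoxy-4-oxobutanoic acid
Conditions: KOH (1.0 equiv), EtOH/H2O, 0 to 23 °C; then 1 M HCl (to pH 3)
Reagents that add atoms: potassium hydroxide, [K+].[OH-]
Why: Mono-saponification of a symmetric diester: the carboxylate formed first repels hydroxide from the second ester, so one equivalent of base should stop at the half-ester; at 0 °C the alpha carbons are not enolised.

Step 3
Reactants: 3 (2R,3R)-2,3-bis(tert-butyldimethylsilyloxy)-4-ethoxy-4-oxobutanoic acid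
Product: 5 (3R,4R)-3,4-bis(tert-butyldimethylsilyloxy)-5,5-dimethyloxolan-2-one, via hydroxy acid 4 (not isolated)
Conditions: MeMgBr (4.5 equiv), THF, −20 to 23 °C; 1 M HCl (to pH 3); then pyridinium p-toluenesulfonate (cat.), toluene, 60 °C
Reagents that add atoms: methylmagnesium bromide, C[Mg]Br
Why: The magnesium carboxylate is inert, so the Grignard reagent adds twice to the ester only (Grignard addition to an ester); the gem-dimethyl carbinol 4 then closes to the trans γ-lactone under mild acid (Thorpe–Ingold-assisted lactonisation) with both stereocentres unchanged.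

Step 4
Reactants: 5 (3R,4R)-3,4-bis(tert-butyldimethylsilyloxy)-5,5-dimethyloxolan-2-one
Product: 6 (3R,4R)-3,4-bis(tert-butyldimethylsilyloxy)-5,5-dimethyloxolan-2-ol (anomer mixture)
Conditions: i-Bu2AlH (1.1 equiv), CH2Cl2, −78 °C; aq. KNaC4H4O6
Reagents that add atoms: none
Why: Partial reduction of a γ-lactone to the lactol; the aluminium hemiacetal is stable at −78 °C, so no diol is formed.

Step 5
Reactants: 6 (3R,4R)-3,4-bis(tert-butyldimethylsilyloxy)-5,5-dimethyloxolan-2-ol
Product: 7 (3R,4S)-3,4-bis(tert-butyldimethylsilyloxy)-2-methylhex-5-yn-2-ol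
Conditions: dimethyl (1-diazo-2-oxopropyl)phosphonate, K2CO3, MeOH, 0 to 23 °C
Reagents that add atoms: dimethyl (1-diazo-2-oxopropyl)phosphonate, COP(=O)(OC)C(=[N+]=[N-])C(C)=O
Why: Ohira–Bestmann (Seyferth–Gilbert) homologation of the hydroxy aldehyde that is in equilibrium with the lactol, a known way from lactols to alkynols; the descriptor of C4 changes to S only because the new alkyne carbon ranks below C3.

Step 6
Reactants: 7 (3R,4S)-3,4-bis(tert-butyldimethylsilyloxy)-2-methylhex-5-yn-2-ol
Product: 8 (3R,4S)-3,4-bis(tert-butyldimethylsilyloxy)-2,2-dimethyl-3,4-dihydro-2H-pyran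
Conditions: W(CO)6 (25 mol%), 1,4-diazabicyclo[2.2.2]octane, THF, hν (350 nm), 60 °C
Reagents that add atoms: none
Why: Endo-selective cycloisomerisation of an alkynol through a tungsten vinylidene: the hydroxyl adds to the metal-bound terminal carbon and protonation releases the six-membered enol ether; the gem-dimethyl group helps ring closure and the amine keeps the medium basic for the acid-labile product.

Step 7
Reactants: 8 (3R,4S)-3,4-bis(tert-butyldimethylsilyloxy)-2,2-dimethyl-3,4-dihydro-2H-pyran
Product: 11 tetramethylammonium pentacarbonyl{[(3R,4S)-3,4-bis(tert-butyldimethylsilyloxy)-2,2-dimethyl-3,4-dihydro-2H-pyran-6-yl]carbonyl}chromate, via 6-lithio dihydropyran 9 (not isolated), via lithium acylchromate 10 (not isolated)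
Conditions: t-BuLi (2.2 equiv), THF, −78 to 0 °C; Cr(CO)6, 0 to 23 °C; Me4NBr, H2O/CH2Cl2
Reagents that add atoms: hexacarbonylchromium, O=C=[Cr](=C=O)(=C=O)(=C=O)(=C=O)=C=O; tetramethylammonium bromide, C[N+](C)(C)C.[Br-]
Why: The vinylic C6–H next to the ring oxygen is removed by t-BuLi (alpha-alkoxyvinyl lithiation of a glycal), and the vinyllithium adds to a carbonyl ligand (first stage of the Fischer carbene synthesis); excess t-BuLi is consumed by THF at 0 °C before Cr(CO)6 is added, and the acylate is isolated as its stable ammonium salt.

Step 8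
Reactants: 11 tetramethylammonium pentacarbonyl{[(3R,4S)-3,4-bis(tert-butyldimethylsilyloxy)-2,2-dimethyl-3,4-dihydro-2H-pyran-6-yl]carbonyl}chromate
Product: 13 pentacarbonyl{[(3R,4S)-3,4-bis(tert-butyldimethylsilyloxy)-2,2-dimethyl-3,4-dihydro-2H-pyran-6-yl][2-(trimethylsilyl)ethoxy]methylidene}chromium, via acetoxycarbene complex 12 (not isolated)
Conditions: AcBr, CH2Cl2, −40 °C; then Me3SiCH2CH2OH, −40 to 0 °C
Reagents that add atoms: 2-(trimethylsilyl)ethanol, C[Si](C)(C)CCO
Why: O-acylation of the acylchromate gives an acyloxycarbene, whose acetate is replaced by the alcohol through addition–elimination at the carbene carbon (alcoholysis of acyloxycarbene complexes); this route installs an alkoxy group that cannot be introduced by direct alkylation.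

Step 9
Reactants: 14 1,3-dimethoxy-2-methylbenzene
Product: 16 3,5-dimethoxy-4-methylphenol, via aryl pinacol boronate 15 (not isolated)
Conditions: [Ir(OMe)(cod)]2 (1 mol%), 4,4'-di-tert-butyl-2,2'-bipyridine, B2pin2 (1.0 equiv), THF, 80 °C; then aq. H2O2, NaOH, 0 °C
Reagents that add atoms: hydrogen peroxide, OO
Why: Iridium-catalysed C–H borylation is sterically controlled and takes the only C–H with no ortho substituent; oxidation of the C–B bond gives the phenol, so the future O1 is the one free oxygen and the two oxygens flanking the methyl group stay as ethers.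

Step 10
Reactants: 16 3,5-dimethoxy-4-methylphenol
Product: 18 1-(6-hydroxy-2,4-dimethoxy-3-methylphenyl)ethan-1-one, via difluoroboron chelate 17 (not isolated)
Conditions: AcOH, BF3·OEt2, 90 °C; then MeOH/H2O, 65 °C
Reagents that add atoms: acetic acid, CC(=O)O
Why: BF3-mediated C-acylation of a phloroglucinol ether (Friedel–Crafts/Fries type) goes ortho to the free hydroxyl because the para position carries the methyl group and the two ortho positions are equivalent; the ketone is held as its boron chelate until hydrolysis.

Step 11
Reactants: 18 1-(6-hydroxy-2,4-dimethoxy-3-methylphenyl)ethan-1-one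
Product: 20 5,7-dimethoxy-6-methyl-2-(methylsulfanyl)-4H-chromen-4-one, via ketene dithioacetal 19 (not isolated)
Conditions: NaH (3.3 equiv), CS2, THF, 0 to 23 °C; MeI (2.1 equiv); then 65 °C
Reagents that add atoms: carbon disulfide, S=C=S; iodomethane, CI
Why: The ketone enolate adds to CS2 and double S-methylation gives the alpha-oxo ketene dithioacetal; the single ortho phenoxide then closes ring C by conjugate addition and loss of methanethiolate, so only the 6-methyl chromone can form.

Step 12
Reactants: 20 5,7-dimethoxy-6-methyl-2-(methylsulfanyl)-4H-chromen-4-one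
Product: 21 3-iodo-5,7-dimethoxy-6-methyl-2-(methylsulfanyl)-4H-chromen-4-one
Conditions: N-iodosuccinimide, DMF, 23 °C, dark
Reagents that add atoms: N-iodosuccinimide, O=C1CCC(=O)N1I
Why: Electrophilic iodination at C3, the nucleophilic alpha carbon of a push–pull O,S-ketene acetal; without acid ring A, deactivated by the C4 carbonyl, should not compete, and no alkene is present yet.

Step 13
Reactants: 21 3-iodo-5,7-dimethoxy-6-methyl-2-(methylsulfanyl)-4H-chromen-4-one
Product: 22 5,7-dihydroxy-3-iodo-6-methyl-2-(methylsulfanyl)-4H-chromen-4-one
Conditions: BBr3 (4 equiv), CH2Cl2, −78 to 0 °C; then H2O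
Reagents that add atoms: none
Why: Lewis acid cleavage of both aryl methyl ethers (the 5-ether helped by chelation to the carbonyl); methyl sulfides and vinyl iodides tolerate BBr3, and nothing acid-sensitive is present at this stage.

Step 14
Reactants: 22 5,7-dihydroxy-3-iodo-6-methyl-2-(methylsulfanyl)-4H-chromen-4-one; 23 3-methylbut-2-enal
Product: 24 5-hydroxy-3-iodo-6,8,8-trimethyl-2-(methylsulfanyl)-4H,8H-pyrano[2,3-f]chromen-4-one
Conditions: ethylenediammonium diacetate (10 mol%), xylene, 120 °C
Reagents that add atoms: none
Why: Amine-catalysed Knoevenagel-type condensation of the enal at C8 gives an ortho-quinone methide that closes by oxa-6π electrocyclisation (chromenylation); C6 is blocked by methyl and the 5-OH is chelated, so only the C8/7-O chromene can form.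

Step 15
Reactants: 24 5-hydroxy-3-iodo-6,8,8-trimethyl-2-(methylsulfanyl)-4H,8H-pyrano[2,3-f]chromen-4-one; 25 ethynyltrimethylsilane
Product: 26 5-hydroxy-6,8,8-trimethyl-2-(methylsulfanyl)-3-[(trimethylsilyl)ethynyl]-4H,8H-pyrano[2,3-f]chromen-4-one
Conditions: Pd(PPh3)2Cl2 (5 mol%), CuI (10 mol%), i-Pr2NEt, THF, 40 °C
Reagents that add atoms: none
Why: Sonogashira coupling of an electron-poor vinyl iodide; a hindered tertiary amine is used because nucleophilic amines open chromones or displace the C2 thioether.

Step 16
Reactants: 26 5-hydroxy-6,8,8-trimethyl-2-(methylsulfanyl)-3-[(trimethylsilyl)ethynyl]-4H,8H-pyrano[2,3-f]chromen-4-one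
Product: 27 3-ethynyl-5-hydroxy-6,8,8-trimethyl-2-(methylsulfanyl)-4H,8H-pyrano[2,3-f]chromen-4-one
Conditions: Bu4NF, AcOH, THF, 0 °C
Reagents that add atoms: none
Why: Fluoride-induced protodesilylation of the alkynylsilane; buffering with acetic acid keeps alkoxide-type nucleophiles away from C2.

Step 17
Reactants: 13 pentacarbonyl{[(3R,4S)-3,4-bis(tert-butyldimethylsilyloxy)-2,2-dimethyl-3,4-dihydro-2H-pyran-6-yl][2-(trimethylsilyl)ethoxy]methylidene}chromium; 27 3-ethynyl-5-hydroxy-6,8,8-trimethyl-2-(methylsulfanyl)-4H,8H-pyrano[2,3-f]chromen-4-one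
Product: 29 3-[(3R,4S)-3,4-bis(tert-butyldimethylsilyloxy)-5-hydroxy-2,2-dimethyl-8-[2-(trimethylsilyl)ethoxy]-3,4-dihydro-2H-chromen-6-yl]-5-hydroxy-6,8,8-trimethyl-2-(methylsulfanyl)-4H,8H-pyrano[2,3-f]chromen-4-one, via tricarbonylchromium arene complex 28 (not isolated)
Conditions: THF (0.05 M), 55 °C, argon; then air, daylight, 23 °C
Reagents that add atoms: none
Why: Thermal loss of one cis carbonyl ligand from 13 frees a site for the alkyne of 27, which inserts into the chromium–carbene bond with its CH carbon bonded to the carbene carbon, giving a vinylcarbene (bond C5'–C6'). Insertion of CO gives a chromium-bound dienylketene (bond C1'–C2'), and ring B closes by thermal 6π electrocyclisation between the ketene carbon and C5 of the dihydropyran (bond C2'–C3'). Tautomerisation of the cyclohexadienone gives the phenol as its Cr(CO)3 complex 28, which air and light decomplex to 29. The closest known reaction type is the Dötz benzannulation of alkenyl(alkoxy)carbene chromium complexes, including those made from lithiated glycals, with terminal alkynes. No stereocentre is formed; C3 and C4 of ring E are spectators under neutral conditions and keep the configuration taken from 1. Regiochemistry is secured by the size difference between hydrogen and the 3-chromonyl group, which puts the chromone next to the CO-derived phenol carbon and hydrogen on C6'. Phenol formation, rather than cyclopentannulation or cyclobutenone formation, is favoured by an alkenyl(alkoxy) chromium carbene in an ethereal solvent at moderate dilution. The C4 carbonyl and the sulfur could trap the vinylcarbene only through four-membered rings, and the chromene alkene is too hindered to be cyclopropanated.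

Step 18
Reactants: 29 3-[(3R,4S)-3,4-bis(tert-butyldimethylsilyloxy)-5-hydroxy-2,2-dimethyl-8-[2-(trimethylsilyl)ethoxy]-3,4-dihydro-2H-chromen-6-yl]-5-hydroxy-6,8,8-trimethyl-2-(methylsulfanyl)-4H,8H-pyrano[2,3-f]chromen-4-one
Product: 30 hexacyclic coumaronochromone with 5-OH free, 5'-O-[2-(trimethylsilyl)ethyl] and (3R,4S)-3,4-bis(tert-butyldimethylsilyloxy) groups on ring E
Conditions: K2CO3, DMF, 60 °C, argon
Reagents that add atoms: none
Why: The C2' phenoxide adds to C2 of the vinylogous thioester and methanethiolate leaves (intramolecular addition–elimination, the type of closure known for 2-(methylsulfanyl)isoflavones with a 2'-hydroxyl); it is 5-endo by ring count but is made feasible by the strong polarisation of C2 and by gaining the aromatic furan.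

Step 19
Reactants: 30 hexacyclic coumaronochromone with 5-OH free, 5'-O-[2-(trimethylsilyl)ethyl] and (3R,4S)-3,4-bis(tert-butyldimethylsilyloxy) groups on ring E
Product: 31 CNP0351839.1, the hexacyclic coumaronochromone with 5-OH, 6-methyl, ring F 2,2-dimethyl-2H-pyran on C7(O)/C8, 5'-OH and ring E (3R,4S)-3,4-dihydroxy-2,2-dimethyl-3,4-dihydro-2H-pyran on C4'(O)/C3'
Conditions: Bu4NF (excess), THF/DMF, 23 then 60 °C; aq. NH4Cl
Reagents that add atoms: none
Why: Fluoride removes the two silyl ethers at 23 °C and, on warming, the aryl 2-(trimethylsilyl)ethyl ether by attack at silicon and beta-elimination of ethene; no acid is used, so the benzylic C4 carbinol keeps its configuration.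

## Compound list

1 | diethyl L-tartrate, diethyl (2R,3R)-2,3-dihydroxybutanedioate | CCOC(=O)[C@H](O)[C@@H](O)C(=O)OCC | starting material
2 | diethyl (2R,3R)-2,3-bis(tert-butyldimethylsilyloxy)butanedioate | CCOC(=O)[C@H](O[Si](C)(C)C(C)(C)C)[C@@H](O[Si](C)(C)C(C)(C)C)C(=O)OCC | intermediate
3 | (2R,3R)-2,3-bis(tert-butyldimethylsilyloxy)-4-ethoxy-4-oxobutanoic acid | CCOC(=O)[C@H](O[Si](C)(C)C(C)(C)C)[C@@H](O[Si](C)(C)C(C)(C)C)C(=O)O | intermediate
4 | (2R,3R)-2,3-bis(tert-butyldimethylsilyloxy)-4-hydroxy-4-methylpentanoic acid | CC(C)(O)[C@H](O[Si](C)(C)C(C)(C)C)[C@@H](O[Si](C)(C)C(C)(C)C)C(=O)O | intermediate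
5 | (3R,4R)-3,4-bis(tert-butyldimethylsilyloxy)-5,5-dimethyloxolan-2-one | CC(C)(O1)[C@H](O[Si](C)(C)C(C)(C)C)[C@@H](O[Si](C)(C)C(C)(C)C)C1=O | intermediate
6 | (3R,4R)-3,4-bis(tert-butyldimethylsilyloxy)-5,5-dimethyloxolan-2-ol, anomer mixture | CC(C)(O1)[C@H](O[Si](C)(C)C(C)(C)C)[C@@H](O[Si](C)(C)C(C)(C)C)C1O | intermediate
7 | (3R,4S)-3,4-bis(tert-butyldimethylsilyloxy)-2-methylhex-5-yn-2-ol | CC(C)(O)[C@H](O[Si](C)(C)C(C)(C)C)[C@@H](O[Si](C)(C)C(C)(C)C)C#C | intermediate
8 | (3R,4S)-3,4-bis(tert-butyldimethylsilyloxy)-2,2-dimethyl-3,4-dihydro-2H-pyran | C1=COC(C)(C)[C@H](O[Si](C)(C)C(C)(C)C)[C@H]1O[Si](C)(C)C(C)(C)C | intermediate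
9 | 6-lithio derivative of 8 | C1=C([Li])OC(C)(C)[C@H](O[Si](C)(C)C(C)(C)C)[C@H]1O[Si](C)(C)C(C)(C)C | intermediate
10 | lithium pentacarbonyl{[(3R,4S)-3,4-bis(tert-butyldimethylsilyloxy)-2,2-dimethyl-3,4-dihydro-2H-pyran-6-yl]carbonyl}chromate | C1=C(C([O-])=[Cr](=C=O)(=C=O)(=C=O)(=C=O)=C=O)OC(C)(C)[C@H](O[Si](C)(C)C(C)(C)C)[C@H]1O[Si](C)(C)C(C)(C)C.[Li+] | intermediate
11 | tetramethylammonium pentacarbonyl{[(3R,4S)-3,4-bis(tert-butyldimethylsilyloxy)-2,2-dimethyl-3,4-dihydro-2H-pyran-6-yl]carbonyl}chromate | C1=C(C([O-])=[Cr](=C=O)(=C=O)(=C=O)(=C=O)=C=O)OC(C)(C)[C@H](O[Si](C)(C)C(C)(C)C)[C@H]1O[Si](C)(C)C(C)(C)C.C[N+](C)(C)C | intermediate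
12 | pentacarbonyl{acetoxy[(3R,4S)-3,4-bis(tert-butyldimethylsilyloxy)-2,2-dimethyl-3,4-dihydro-2H-pyran-6-yl]methylidene}chromium | C1=C(C(OC(C)=O)=[Cr](=C=O)(=C=O)(=C=O)(=C=O)=C=O)OC(C)(C)[C@H](O[Si](C)(C)C(C)(C)C)[C@H]1O[Si](C)(C)C(C)(C)C | intermediate
13 | pentacarbonyl{[(3R,4S)-3,4-bis(tert-butyldimethylsilyloxy)-2,2-dimethyl-3,4-dihydro-2H-pyran-6-yl][2-(trimethylsilyl)ethoxy]methylidene}chromium | C1=C(C(OCC[Si](C)(C)C)=[Cr](=C=O)(=C=O)(=C=O)(=C=O)=C=O)OC(C)(C)[C@H](O[Si](C)(C)C(C)(C)C)[C@H]1O[Si](C)(C)C(C)(C)C | intermediate
14 | 1,3-dimethoxy-2-methylbenzene (2,6-dimethoxytoluene) | COc1cccc(OC)c1C | starting material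
15 | 2-(3,5-dimethoxy-4-methylphenyl)-4,4,5,5-tetramethyl-1,3,2-dioxaborolane | COc1cc(B2OC(C)(C)C(C)(C)O2)cc(OC)c1C | intermediate
16 | 3,5-dimethoxy-4-methylphenol | COc1cc(O)cc(OC)c1C | intermediate
17 | difluoroboron chelate of 18 (2,2-difluoro-5,7-dimethoxy-4,6-dimethyl-1,3,2-benzodioxaborinine) | CC1=[O+][B-](F)(F)Oc2cc(OC)c(C)c(OC)c12 | intermediate
18 | 1-(6-hydroxy-2,4-dimethoxy-3-methylphenyl)ethan-1-one | CC(=O)c1c(O)cc(OC)c(C)c1OC | intermediate
19 | 1-(6-hydroxy-2,4-dimethoxy-3-methylphenyl)-3,3-bis(methylsulfanyl)prop-2-en-1-one | CSC(SC)=CC(=O)c1c(O)cc(OC)c(C)c1OC | intermediate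
20 | 5,7-dimethoxy-6-methyl-2-(methylsulfanyl)-4H-chromen-4-one | Cc1c(OC)cc2oc(SC)cc(=O)c2c1OC | intermediate
21 | 3-iodo-5,7-dimethoxy-6-methyl-2-(methylsulfanyl)-4H-chromen-4-one | Cc1c(OC)cc2oc(SC)c(I)c(=O)c2c1OC | intermediate
22 | 5,7-dihydroxy-3-iodo-6-methyl-2-(methylsulfanyl)-4H-chromen-4-one | Cc1c(O)cc2oc(SC)c(I)c(=O)c2c1O | intermediate
23 | 3-methylbut-2-enal | CC(C)=CC=O | starting material
24 | 5-hydroxy-3-iodo-6,8,8-trimethyl-2-(methylsulfanyl)-4H,8H-pyrano[2,3-f]chromen-4-one | Cc1c2c(c3oc(SC)c(I)c(=O)c3c1O)C=CC(C)(C)O2 | intermediate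
25 | ethynyltrimethylsilane | C[Si](C)(C)C#C | starting material
26 | 5-hydroxy-6,8,8-trimethyl-2-(methylsulfanyl)-3-[(trimethylsilyl)ethynyl]-4H,8H-pyrano[2,3-f]chromen-4-one | Cc1c2c(c3oc(SC)c(C#C[Si](C)(C)C)c(=O)c3c1O)C=CC(C)(C)O2 | intermediate
27 | 3-ethynyl-5-hydroxy-6,8,8-trimethyl-2-(methylsulfanyl)-4H,8H-pyrano[2,3-f]chromen-4-one | Cc1c2c(c3oc(SC)c(C#C)c(=O)c3c1O)C=CC(C)(C)O2 | intermediate
28 | tricarbonylchromium complex of 29, chromium bound to ring B | Oc1c2c(c(OCC[Si](C)(C)C)cc1-c1c(SC)oc3c(c1=O)c(O)c(C)c1c3C=CC(C)(C)O1)OC(C)(C)[C@H](O[Si](C)(C)C(C)(C)C)[C@H]2O[Si](C)(C)C(C)(C)C.O=C=[Cr](=C=O)=C=O | intermediate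
29 | 3-[(3R,4S)-3,4-bis(tert-butyldimethylsilyloxy)-5-hydroxy-2,2-dimethyl-8-[2-(trimethylsilyl)ethoxy]-3,4-dihydro-2H-chromen-6-yl]-5-hydroxy-6,8,8-trimethyl-2-(methylsulfanyl)-4H,8H-pyrano[2,3-f]chromen-4-one | Oc1c2c(c(OCC[Si](C)(C)C)cc1-c1c(SC)oc3c(c1=O)c(O)c(C)c1c3C=CC(C)(C)O1)OC(C)(C)[C@H](O[Si](C)(C)C(C)(C)C)[C@H]2O[Si](C)(C)C(C)(C)C | intermediate
30 | hexacyclic coumaronochromone, 5-OH free, 5'-O-[2-(trimethylsilyl)ethyl], ring E (3R,4S)-3,4-bis(tert-butyldimethylsilyloxy) | Cc1c2c(c3oc4oc5c6c(c(OCC[Si](C)(C)C)cc5c4c(=O)c3c1O)OC(C)(C)[C@H](O[Si](C)(C)C(C)(C)C)[C@H]6O[Si](C)(C)C(C)(C)C)C=CC(C)(C)O2 | intermediate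
31 | CNP0351839.1, hexacyclic coumaronochromone with 5-OH, 6-methyl, ring F chromene, 5'-OH and ring E (3R,4S)-trans-diol | Cc1c2c(c3oc4oc5c6c(c(O)cc5c4c(=O)c3c1O)OC(C)(C)[C@H](O)[C@H]6O)C=CC(C)(C)O2 | target

## Step count and least certain steps

Total: 19 steps. Longest linear sequence: 11 steps (steps 1 to 8, then 17 to 19; the arm of steps 9 to 16 followed by 17 to 19 is equally long).

Step 17 (key step). What may go wrong: the thioether or the chelated phenol may bind the unsaturated chromium centre and stop alkyne insertion, or the hindered, conjugated alkyne may insert so slowly that the carbene decomposes; diversion of the vinylketene to cyclobutenone or cyclopentannulation products is also possible. Fallback: take the chromone out of the benzannulation. Setting out from 13, heating with 2-ethynyl-4,4,5,5-tetramethyl-1,3,2-dioxaborolane under the conditions of step 17 should give the ortho-borylated phenol (3R,4S)-3,4-bis(tert-butyldimethylsilyloxy)-2,2-dimethyl-6-(4,4,5,5-tetramethyl-1,3,2-dioxaborolan-2-yl)-8-[2-(trimethylsilyl)ethoxy]-3,4-dihydro-2H-chromen-5-ol F1, with boron next to the new hydroxyl on steric grounds. Suzuki coupling of F1 with iodide 24 (Pd(dppf)Cl2, K3PO4, dioxane/H2O, 60 °C) then forms the C3–C1' bond and comes back to the route at 29.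

Step 8. What may go wrong: the acetoxycarbene may decompose before the alcohol intercepts it, or the alcohol may add in conjugate fashion to the alkenyl carbene. Fallback: setting out from 11, O-methylation with MeOTf (CH2Cl2, 0 °C) gives the methoxycarbene complex pentacarbonyl{[(3R,4S)-3,4-bis(tert-butyldimethylsilyloxy)-2,2-dimethyl-3,4-dihydro-2H-pyran-6-yl](methoxy)methylidene}chromium F2. Alkoxide-catalysed alkoxy exchange with 2-(trimethylsilyl)ethanol (catalytic NaOCH2CH2SiMe3, THF, 0 °C), a substitution at the carbene carbon through a tetrahedral adduct, then comes back to the route at 13.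

Step 6. What may go wrong: the hindered tertiary hydroxyl may fail to add to the tungsten vinylidene, cyclisation may go exo to a methylene-oxolane, or the silyl ethers may suffer under irradiation. Fallback: setting out from 7, anti-Markovnikov hydration of the alkyne (dicyclohexylborane, then NaBO3) gives an aldehyde that closes at once to the six-membered lactol (4S,5R)-4,5-bis(tert-butyldimethylsilyloxy)-6,6-dimethyloxan-2-ol F3. Mesylation and elimination (MsCl, Et3N, CH2Cl2, −20 to 40 °C), the usual dehydration of 2-deoxy lactols to glycals, comes back to the route at 8.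

Step 12. What may go wrong: iodination at C8 of ring A may compete with C3, giving a regioisomer or a di-iodide. Fallback: change the order so that ring A has no free position. Setting out from 20, BBr3 gives 5,7-dihydroxy-6-methyl-2-(methylsulfanyl)-4H-chromen-4-one F4; chromenylation with 23 as in step 14 gives 5-hydroxy-6,8,8-trimethyl-2-(methylsulfanyl)-4H,8H-pyrano[2,3-f]chromen-4-one F5; iodination of F5 at C3 with N-iodosuccinimide in dry DMF comes back to the route at 24. The competitor is then the chromene alkene instead of an arene C–H.

Step 19. What may go wrong: the aryl 2-(trimethylsilyl)ethyl ether may cleave incompletely at temperatures the polyphenol tolerates, or hydroxide in wet fluoride may open ring C at C2. Fallback: separate the two deprotections. Setting out from 30, BF3·OEt2 (CH2Cl2, −20 °C) cleaves the 2-(trimethylsilyl)ethyl ether by beta-silyl fragmentation while the silyl ethers still shield the benzylic carbinol, giving the 5'-phenol with ring E (3R,4S)-3,4-bis(tert-butyldimethylsilyloxy) groups F6. Bu4NF in THF at 23 °C then removes the two silyl ethers and comes back to the route at 31.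

## Further compounds

F1 | step 17 | (3R,4S)-3,4-bis(tert-butyldimethylsilyloxy)-2,2-dimethyl-6-(4,4,5,5-tetramethyl-1,3,2-dioxaborolan-2-yl)-8-[2-(trimethylsilyl)ethoxy]-3,4-dihydro-2H-chromen-5-ol | Oc1c2c(c(OCC[Si](C)(C)C)cc1B1OC(C)(C)C(C)(C)O1)OC(C)(C)[C@H](O[Si](C)(C)C(C)(C)C)[C@H]2O[Si](C)(C)C(C)(C)C
F2 | step 8 | pentacarbonyl{[(3R,4S)-3,4-bis(tert-butyldimethylsilyloxy)-2,2-dimethyl-3,4-dihydro-2H-pyran-6-yl](methoxy)methylidene}chromium | C1=C(C(OC)=[Cr](=C=O)(=C=O)(=C=O)(=C=O)=C=O)OC(C)(C)[C@H](O[Si](C)(C)C(C)(C)C)[C@H]1O[Si](C)(C)C(C)(C)C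
F3 | step 6 | (4S,5R)-4,5-bis(tert-butyldimethylsilyloxy)-6,6-dimethyloxan-2-ol | CC(C)(O1)[C@H](O[Si](C)(C)C(C)(C)C)[C@@H](O[Si](C)(C)C(C)(C)C)CC1O
F4 | step 12 | 5,7-dihydroxy-6-methyl-2-(methylsulfanyl)-4H-chromen-4-one | Cc1c(O)cc2oc(SC)cc(=O)c2c1O
F5 | step 12 | 5-hydroxy-6,8,8-trimethyl-2-(methylsulfanyl)-4H,8H-pyrano[2,3-f]chromen-4-one | Cc1c2c(c3oc(SC)cc(=O)c3c1O)C=CC(C)(C)O2
F6 | step 19 | hexacyclic coumaronochromone with 5-OH and 5'-OH free and ring E (3R,4S)-3,4-bis(tert-butyldimethylsilyloxy) | Cc1c2c(c3oc4oc5c6c(c(O)cc5c4c(=O)c3c1O)OC(C)(C)[C@H](O[Si](C)(C)C(C)(C)C)[C@H]6O[Si](C)(C)C(C)(C)C)C=CC(C)(C)O2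
A1 | alternative 1 | alpha-hydroxy ketone joining the ring A aroyl group (2-MOM, 4,6-diallyl, 5-methyl) to C1' of ring B/E (free C2' phenol, 5'-O-acetyl, (3R,4S)-diol diacetate) | Oc1c2c(c(OC(C)=O)cc1C(O)C(=O)c1c(OCOC)cc(OCC=C)c(C)c1OCC=C)OC(C)(C)[C@H](OC(C)=O)[C@H]2OC(C)=O
A2 | alternative 1 | aroyl ortho-quinone methide from A1 | O=C1C2=C(C(OC(C)=O)=CC1=CC(=O)c1c(OCOC)cc(OCC=C)c(C)c1OCC=C)OC(C)(C)[C@H](OC(C)=O)[C@H]2OC(C)=O
A3 | alternative 1 | tert-butyl isocyanide | CC(C)(C)[N+]#[C-]
A4 | alternative 1 | ring B/E 2-(tert-butylamino)benzofuran with the ring A aroyl group on C3 | CC(C)(C)Nc1oc2c3c(c(OC(C)=O)cc2c1C(=O)c1c(OCOC)cc(OCC=C)c(C)c1OCC=C)OC(C)(C)[C@H](OC(C)=O)[C@H]3OC(C)=O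
A5 | alternative 2 | 7,4'-bis(1,1-dimethylprop-2-ynyl) ether of the tetracyclic 5-hydroxy-6-methyl-5'-acetoxy coumaronochromone | Cc1c(OC(C)(C)C#C)cc2oc3oc4cc(OC(C)(C)C#C)c(OC(C)=O)cc4c3c(=O)c2c1O
A6 | alternative 2 | hexacyclic bis-chromene, 5'-O-acetyl, ring E still an alkene | Cc1c2c(c3oc4oc5c6c(c(OC(C)=O)cc5c4c(=O)c3c1O)OC(C)(C)C=C6)C=CC(C)(C)O2
A7 | alternative 3 | 5,7-bis(methoxymethoxy)-2,2,6-trimethyl-4H-1,3-benzodioxin-4-one | Cc1c(OCOC)cc2OC(C)(C)OC(=O)c2c1OCOC
A8 | alternative 3 | quinoketene from A7, 3,5-bis(methoxymethoxy)-4-methyl-6-(oxomethylidene)cyclohexa-2,4-dien-1-one | O=C=C1C(=O)C=C(OCOC)C(C)=C1OCOC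
A9 | alternative 3 | ring B/E 2-(tert-butyldimethylsilyloxy)benzofuran, 5'-O-acetyl, (3R,4S)-diol diacetate | CC(C)(C)[Si](C)(C)Oc1oc2c3c(c(OC(C)=O)cc2c1)OC(C)(C)[C@H](OC(C)=O)[C@H]3OC(C)=O
A10 | alternative 3 | pentacyclic coumaronochromone lacking ring F, 5,7-bis-MOM, 5'-O-acetyl, (3R,4S)-diol diacetate | Cc1c(OCOC)cc2oc3oc4c5c(c(OC(C)=O)cc4c3c(=O)c2c1OCOC)OC(C)(C)[C@H](OC(C)=O)[C@H]5OC(C)=O
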